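**Plan**

1. Cuts: the C1=C2–C3 lactone is masked as its allylic lactol methyl ether. The C11 ester, the C12–C13 bond and the C8–O bond lead back to a cyclohept-7-ene carrying C10(OH)(CO2Me); C8–O comes from iodolactonization by C12, and C12–C13 from opening that lactone with a (Z)-propenyl metal.
2. The C9–C10 ring bond is cut by a retro-[2,3]-Wittig shift, which re-forms a C7–O–C10 ether. The carbocycle becomes a C-(E)-propenyl pyranuronate whose C7, C6, C5, C11, C10, C12 are C-1 to C-6 of a hexose. The enabling feature is the tertiary carbinol C10 that bears the carbonyl carbon C12 and sits next to the methyl-bearing C9, two atoms from C7 (α-hydroxy-β-methyl-γ,δ-unsaturated acid pattern), in a ring whose trans C5/C11 oxygens are those of D-glucal C-3/C-4.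
3. C6–C2 and C7–C8 are cut by a radical cyclization/allyl-transfer cascade on a 3-O-(2-iodoallyl) mixed acetal of D-glucal (C1–C3 from methoxyallene).
4. Forward order of rings: pyran (bought, sacrificial) → tetrahydrofuran O4–C3–C2–C6–C5, the later lactone ring (step 3) → cycloheptene by ring expansion (step 7, last ring of the skeleton) → temporary bridged lactone (steps 8–10).
5. Stereochemistry: C5 and C11 are bought with D-glucal. C6 and the sacrificial C7 centre come from the tethered cyclization and axial radical trapping. C9 and C10 are relayed from C7 and the E alkene in the key step. C8 is delivered from C12. The Z enone comes from (Z)-prop-1-enyllithium.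

Key step: step 7

Atom numbers used below (as in 30): C1 (=CH2), C2, C3 (lactone C=O), O4, C5 (OCH), C6 (ring-fusion CH), C7 (CH2), C8 (CHOH), C9 (CHCH3), C10 (C–OH), C11 (CHO-acyl), C12 (ketone C), C13=C14, C15 (CH3).

Assumption: the mixed-acetal carbon C3 is carried as both epimers (it ends as the lactone carbonyl); D-glucal, methoxyallene and (Z)-1-bromoprop-1-ene are bought.

**Route**

Step 1
Reactants: 1 D-glucal; 2 di-tert-butylsilyl bis(trifluoromethanesulfonate)
Product: 3 4,6-O-(di-tert-butylsilanediyl)-D-glucal
Conditions: tBu2Si(OTf)2, pyridine, DMF, −40 °C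
Reagents that add atoms: di-tert-butylsilyl bis(trifluoromethanesulfonate), CC(C)(C)[Si](OS(=O)(=O)C(F)(F)F)(OS(=O)(=O)C(F)(F)F)C(C)(C)C
Why: Cyclic silylene formation (silyl ether protection) engages the 4,6-diol as a six-membered ring faster than the allylic 3-OH, which leaves the future O4 free and locks the pyran conformation; no stereocenter is made.

Step 2
Reactants: 3 4,6-O-(di-tert-butylsilanediyl)-D-glucal; 4 methoxyallene; 5 N-iodosuccinimide
Product: 6 3-O-(2-iodo-1-methoxyprop-2-en-1-yl)-4,6-O-(di-tert-butylsilanediyl)-D-glucal (both acetal epimers)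
Conditions: methoxyallene (5 equiv), NIS, CH2Cl2, −60 → −20 °C
Reagents that add atoms: methoxyallene, COC=C=C; N-iodosuccinimide, O=C1CCC(=O)N1I
Why: Iodoalkoxylation (cohalogenation) of the alkoxyallene: iodonium attack at the central allene carbon gives a 2-iodoallyl oxocarbenium ion that the free hydroxyl captures as the mixed acetal, the excess of the more electron-rich allene keeping NIS away from the glycal alkene; the acetal carbon forms as both epimers.

Step 3
Reactants: 6 iodoallyl mixed acetal; 7 allyltributylstannane
Product: 8 silylene-protected bicyclic C-allyl glycoside (C7 α-allyl; C6–C2 bond β and cis to O4; 3-methoxy-2-methylenetetrahydrofuran O4–C3–C2–C6–C5)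
Conditions: allylSnBu3 (4 equiv), AIBN (0.2 equiv), PhH, 80 °C
Reagents that add atoms: allyltributylstannane, C=CC[Sn](CCCC)(CCCC)CCCC
Why: Ueno–Stork-type 5-exo-trig cyclization of the vinyl radical onto C6 followed by Keck radical allylation of the resulting C7 (anomeric) radical: the O4 tether forces the new C6–C2 bond cis to O4, and the stannane is attacked axially, trans to that branch, in the silylene-locked chair, so the allyl group enters on the α face of C7.

Step 4
Reactants: 8 bicyclic C-allyl glycoside
Product: 9 the corresponding C7 α-(E)-prop-1-enyl glycoside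
Conditions: RuHCl(CO)(PPh3)3 (5 mol %), toluene, 80 °C
Reagents that add atoms: none
Why: Ruthenium hydride-catalysed alkene isomerization (insertion/β-hydride elimination) moves the terminal double bond one position to the (E)-prop-1-enyl group, the Z isomer being disfavoured by allylic strain against the ring and the 1,1-disubstituted exocyclic alkene inserting much more slowly.

Step 5
Reactants: 9 silylene-protected C-(E)-propenyl glycoside
Product: 10 the C11,C12-diol (free secondary C11–OH and primary C12–OH)
Conditions: HF·pyridine, pyridine, THF, 0 °C → rt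
Reagents that add atoms: none
Why: Fluoride cleavage of the silylene frees both hydroxyls, and the pyridine buffer spares the allylic methyl acetal.

Step 6
Reactants: 10 diol; 11 water; 12 iodomethane
Product: 14 methyl uronate (C12 = CO2Me, C11–OH free), via uronic acid 13 (not isolated)
Conditions: TEMPO (0.2 equiv), PhI(OAc)2 (2.5 equiv), CH2Cl2/H2O, rt; then MeI, KHCO3, DMF, rt
Reagents that add atoms: water, O; iodomethane, CI
Why: Oxoammonium (TEMPO) oxidation is selective for the primary alcohol and carries it through the aldehyde hydrate to the uronic acid without touching the secondary C11–OH or the alkenes, and carboxylate O-alkylation then gives the methyl ester.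

Step 7
Reactants: 14 methyl uronate
Product: 16 methyl 10,11-dihydroxy-9-methylcyclohept-7-ene-10-carboxylate fused at C5/C6 to the 3-methoxy-2-methylenetetrahydrofuran (C5, C6, C9, C10, C11 configured as in 30), via dilithium alkoxide enolate 15 (not isolated)
Conditions: LiN(iPr)2 (2.5 equiv), THF, −78 → −20 °C; aq NH4Cl
Reagents that add atoms: none
Why: Proposed new method: LiN(iPr)2 first forms the C11 alkoxide (a β-hydroxy ester dianion of the Fráter–Seebach type, which shuts off E1cB loss of O11) and then the C10 ester enolate, whose carbanion carbon attacks C9 of the axial (E)-propenyl group across the ring oxygen while the allylic C7–O bond breaks, a concerted suprafacial [2,3]-Wittig shift that turns the tetrahydropyran into the cycloheptene and the ring oxygen into the C10 alkoxide. The closest known reactions are the [2,3]-Wittig rearrangement of open-chain α-allyloxy ester enolates and carboxylic acid dianions and the [2,3]-Wittig ring expansion of 2-metallated 6-vinyltetrahydropyrans to cycloheptenols; their combination on a uronate enolate is not documented. The seven-membered ring is closed by the C9–C10 bond through a five-membered envelope transition state held inside an 8-oxabicyclo[3.2.1]oct-6-ene-like array (C7 and C10 as bridgeheads, oxygen as the one-atom bridge), so the new ring alkene C7=C8 is necessarily cis. C10 is set because the enolate can only be reached on the face that carries the axial C7 substituent (relay from C7, set in step 3), which leaves the new hydroxyl trans to O11 and C12 cis to it; C9 is set by the E geometry, which puts the methyl group exo, on the side of the oxygen bridge and hence cis to the C10 hydroxyl. The step needs the [2,3] path to win over the [1,2] shift, β-elimination and C-attack through C12 ([3,3] type); low temperature, the lithium enolate in place of a silyl ketene acetal, the O11 alkoxide and a ground-state chair with axial propenyl and equatorial ester should secure this.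

Step 8
Reactants: 16 cycloheptene hydroxy ester; 17 lithium hydroxide; 18 iodine
Product: 20 bridged iodolactone (C12(=O)–O–C8, iodine on C7 anti to the lactone oxygen; C10–OH and C11–OH free), via lithium carboxylate 19 (not isolated)
Conditions: LiOH, THF/H2O, rt; then NaHCO3, I2, 0 °C, dark
Reagents that add atoms: lithium hydroxide, [Li+].[OH-]; iodine, II
Why: Ester saponification followed by kinetic iodolactonization: the C12 carboxylate, fixed on the upper face of C10, opens the iodonium ion of C7=C8 in the 5-exo mode, which places oxygen on C8 cis to C12 (the C8 configuration of the target) and iodine anti on C7.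

Step 9
Reactants: 20 bridged iodolactone
Product: 21 bridged γ-lactone with C7 as CH2
Conditions: Bu3SnH, AIBN, toluene, 80 °C
Reagents that add atoms: none
Why: Radical chain hydrodeiodination with tin hydride turns C7 into the CH2 group; the lactone, the acetal and the free hydroxyls are inert under these neutral conditions.

Step 10
Reactants: 21 bridged γ-lactone; 22 (Z)-1-bromoprop-1-ene
Product: 24 8,10,11-triol (Z)-enone (C12 ketone with (Z)-prop-1-enyl; lactone ring still masked as the methyl acetal), via (Z)-prop-1-enyllithium 23 (not isolated)
Conditions: (Z)-1-bromopropene (3.5 equiv), t-BuLi (7 equiv), Et2O, −78 °C; then 21, THF, −78 → −40 °C; aq NH4Cl at −78 °C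
Reagents that add atoms: (Z)-1-bromoprop-1-ene, C/C=C\Br
Why: Bromine–lithium exchange proceeds with retention of the Z geometry, and the alkenyllithium, after deprotonating the two hydroxyls, adds once to the strained α-oxy lactone because the bicyclic lithium hemiketalate survives until the cold quench, when it collapses to the (Z)-enone and releases C8–OH; the acetal-masked lactone ring does not react.

Step 11
Reactants: 24 triol (Z)-enone; 25 chlorotriethylsilane
Product: 26 C8 triethylsilyl ether
Conditions: Et3SiCl (1.1 equiv), imidazole, CH2Cl2, −20 °C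
Reagents that add atoms: chlorotriethylsilane, CC[Si](Cl)(CC)CC
Why: Silyl ether formation is governed by sterics: C8–OH, flanked by CH2 and CHCH3, should react before C11–OH, which sits between the quaternary C10 and C5, and before the tertiary C10–OH.

Step 12
Reactants: 26 C8 triethylsilyl ether; 27 3-methylbutanoyl chloride
Product: 28 C11 3-methylbutanoate, C8 triethylsilyl ether
Conditions: 3-methylbutanoyl chloride, pyridine, CH2Cl2, 0 °C → rt
Reagents that add atoms: 3-methylbutanoyl chloride, CC(C)CC(Cl)=O
Why: Acylation of the only remaining secondary hydroxyl with the acid chloride and pyridine; no nucleophilic catalyst is used, so the Z enone is not exposed to conjugate addition–elimination.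

Step 13
Reactants: 28 protected ester; 11 water
Product: 29 α-methylene lactol (C3 hemiacetal, both anomers), C8–OH free
Conditions: AcOH/THF/H2O (3:1:1), rt
Reagents that add atoms: water, O
Why: Mild acid hydrolysis cleaves the allylic methyl acetal through its stabilized oxocarbenium ion and removes the triethylsilyl ether in the same operation.

Step 14
Reactants: 29 α-methylene lactol
Product: 30 target CNP0186412.2
Conditions: MnO2 (activated, excess), CH2Cl2, rt
Reagents that add atoms: none
Why: MnO2 oxidizes the lactol, whose hemiacetal hydroxyl is allylic to the exocyclic methylene, to the α-methylene lactone and should leave the saturated C8–OH, the tertiary C10–OH and the Z enone alone (allylic alcohol oxidation).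

**Compound list**

1 | D-glucal | OC[C@H]1OC=C[C@@H](O)[C@@H]1O | starting material
2 | di-tert-butylsilyl bis(trifluoromethanesulfonate) | CC(C)(C)[Si](OS(=O)(=O)C(F)(F)F)(OS(=O)(=O)C(F)(F)F)C(C)(C)C | starting material
3 | 4,6-O-(di-tert-butylsilanediyl)-D-glucal | C1=C[C@@H](O)[C@@H]2O[Si](C(C)(C)C)(C(C)(C)C)OC[C@H]2O1 | intermediate
4 | methoxyallene | COC=C=C | starting material
5 | N-iodosuccinimide | O=C1CCC(=O)N1I | starting material
6 | 3-O-(2-iodo-1-methoxyprop-2-en-1-yl)-4,6-O-(di-tert-butylsilanediyl)-D-glucal, acetal epimers | C1=C[C@@H](OC(OC)C(I)=C)[C@@H]2O[Si](C(C)(C)C)(C(C)(C)C)OC[C@H]2O1 | intermediate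
7 | allyltributylstannane | C=CC[Sn](CCCC)(CCCC)CCCC | starting material
8 | silylene-protected C7 α-allyl glycoside with cis-fused 3-methoxy-2-methylenetetrahydrofuran (C6–C2 β, cis to O4; C3 epimers) | C=CC[C@H]1O[C@@H]2CO[Si](C(C)(C)C)(C(C)(C)C)O[C@H]2[C@@H]2OC(OC)C(=C)[C@H]12 | intermediate
9 | C7 α-(E)-prop-1-enyl analogue of 8 | C/C=C/[C@H]1O[C@@H]2CO[Si](C(C)(C)C)(C(C)(C)C)O[C@H]2[C@@H]2OC(OC)C(=C)[C@H]12 | intermediate
10 | C11,C12-diol of 9 | C/C=C/[C@H]1O[C@H](CO)[C@@H](O)[C@@H]2OC(OC)C(=C)[C@H]12 | intermediate
11 | water | O | starting material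
12 | iodomethane | CI | starting material
13 | uronic acid (C12 = CO2H) | C/C=C/[C@H]1O[C@H](C(O)=O)[C@@H](O)[C@@H]2OC(OC)C(=C)[C@H]12 | intermediate
14 | methyl uronate (C12 = CO2Me, C11–OH free, C7 α-(E)-propenyl) | C/C=C/[C@H]1O[C@H](C(=O)OC)[C@@H](O)[C@@H]2OC(OC)C(=C)[C@H]12 | intermediate
15 | dilithium C11 alkoxide/C10 ester enolate of 14 | C/C=C/[C@H]1OC(=C([O-])OC)[C@@H]([O-])[C@@H]2OC(OC)C(=C)[C@H]12.[Li+].[Li+] | intermediate
16 | methyl 10,11-dihydroxy-9-methylcyclohept-7-ene-10-carboxylate fused to the methylene-tetrahydrofuran acetal (C5, C6, C9, C10, C11 as in 30) | COC(=O)[C@]1(O)[C@@H](C)C=C[C@H]2C(=C)C(OC)O[C@H]2[C@@H]1O | intermediate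
17 | lithium hydroxide | [Li+].[OH-] | starting material
18 | iodine | II | starting material
19 | lithium carboxylate of 16 | [Li+].[O-]C(=O)[C@]1(O)[C@@H](C)C=C[C@H]2C(=C)C(OC)O[C@H]2[C@@H]1O | intermediate
20 | bridged iodolactone (C12–O–C8, C7–I anti) | O=C1O[C@@H]2[C@@H](I)[C@H]3C(=C)C(OC)O[C@H]3[C@H](O)[C@@]1(O)[C@H]2C | intermediate
21 | bridged γ-lactone (C7 = CH2) | O=C1O[C@@H]2C[C@H]3C(=C)C(OC)O[C@H]3[C@H](O)[C@@]1(O)[C@H]2C | intermediate
22 | (Z)-1-bromoprop-1-ene | C/C=C\Br | starting material
23 | (Z)-prop-1-enyllithium | C/C=C\[Li] | intermediate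
24 | 8,10,11-triol (Z)-enone, lactone ring as methyl acetal | C=C1C(OC)O[C@@H]2[C@H]1C[C@@H](O)[C@H](C)[C@@](O)(C(=O)/C=C\C)[C@H]2O | intermediate
25 | chlorotriethylsilane | CC[Si](Cl)(CC)CC | starting material
26 | C8 triethylsilyl ether of 24 | C=C1C(OC)O[C@@H]2[C@H]1C[C@@H](O[Si](CC)(CC)CC)[C@H](C)[C@@](O)(C(=O)/C=C\C)[C@H]2O | intermediate
27 | 3-methylbutanoyl chloride | CC(C)CC(Cl)=O | starting material
28 | C11 3-methylbutanoate of 26 | C=C1C(OC)O[C@@H]2[C@H]1C[C@@H](O[Si](CC)(CC)CC)[C@H](C)[C@@](O)(C(=O)/C=C\C)[C@H]2OC(=O)CC(C)C | intermediate
29 | α-methylene lactol (C3–OH, both anomers), C8–OH free | C=C1C(O)O[C@@H]2[C@H]1C[C@@H](O)[C@H](C)[C@@](O)(C(=O)/C=C\C)[C@H]2OC(=O)CC(C)C | intermediate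
30 | CNP0186412.2 | C=C1C(=O)O[C@@H]2[C@H]1C[C@@H](O)[C@H](C)[C@@](O)(C(=O)/C=C\C)[C@H]2OC(=O)CC(C)C | target

**Totals and risks**

Total step count: 14. Longest linear sequence: 14 (from D-glucal).

Step 7. The dianion may fail to rearrange, or may divert to a [1,2] shift, to loss of O11 or to C-attack through C12.

Step 10. Double addition, retro-aldol cleavage of the C10–C11 bond in the alkoxide, or Z to E isomerization may occur. The fallback sets out from 21 and comes back at 24. iBu2AlH at −78 °C reduces the lactone to the bridged lactol F1. (Z)-Prop-1-enyllithium 23 premixed with CeCl3 adds to this masked aldehyde to give the allylic alcohol F2 (both carbinol epimers). MnO2 then oxidizes only the allylic alcohol and returns to 24.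

Step 11. Silylation may not distinguish O8 from O11. The fallback sets out from 24 and comes back at 29. The 10,11-diol is acylated directly through its stannylene acetal (Bu2SnO, toluene, then 3-methylbutanoyl chloride 27), which activates the secondary oxygen of the diol and leaves the isolated C8–OH, giving the C11 ester with free C8–OH F3. Hydrolysis under the conditions of step 13 returns to 29.

Further compounds
F1 | step 10 | bridged lactol from 21 (C12 hemiacetal, both epimers) | OC1O[C@@H]2C[C@H]3C(=C)C(OC)O[C@H]3[C@H](O)[C@@]1(O)[C@H]2C
F2 | step 10 | (Z)-allylic alcohol tetraol (C12 carbinol, both epimers) | C=C1C(OC)O[C@@H]2[C@H]1C[C@@H](O)[C@H](C)[C@@](O)(C(O)/C=C\C)[C@H]2O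
F3 | step 11 | C11 3-methylbutanoate with free C8–OH, lactone ring as methyl acetal | C=C1C(OC)O[C@@H]2[C@H]1C[C@@H](O)[C@H](C)[C@@](O)(C(=O)/C=C\C)[C@H]2OC(=O)CC(C)C
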